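**Plan**

1. Target: (2S,4R)-2-heptadecyl-4-hydroxy-2,3,4,6,7,8-hexahydro-5H-chromen-5-one, with the C2 chain and C4 hydroxyl cis (chromene numbering; pyran = ring A, carbocycle = ring B).
2. Retrosynthesis: mask C4–OH as a silyl ether, then cut ring B at C4a–C5 and at C7–C8. This removes C5–C6–C7 as acryloyl chloride and leaves a 4-silyloxy-6-methyl-3,4-dihydro-2H-pyran. C4–O is traced back to the ketone of a 2,3-dihydro-4H-pyran-4-one, O1–C8a is cut to a β-hydroxy ynone, and that to a Weinreb amide, a β-keto ester, and octadecanoyl chloride plus Meldrum's acid.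
3. Enabling feature: O1–C8a=C4a is an enol ether. C4a is its nucleophilic carbon, and the methyl on C8a (the future C8) becomes vinylogously enolisable once C4a carries an acyl group. This 1,3-bis-nucleophile matches the 1,3-bis-electrophile acryloyl (C5 acyl carbon, C7 β-carbon), and their union is the vinylogous ester C8a=C4a–C5=O of ring B.
4. Forward order: C20 chain (steps 1–4), ring A by 6-endo-dig closure (step 5), C4 carbinol (steps 6–7), ring B by one-pot C-acylation/6π electrocyclisation (step 8), desilylation (step 9). C4 is reduced before the annulation because a C4 ketone would let ring A open by β-elimination of O1 under base and could not later be told from C5=O.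
5. Stereochemistry: C2 (S) from asymmetric hydrogenation of the β-keto ester with the (S)-BINAP ruthenium catalyst; C4 (R) from substrate-controlled Luche reduction of the dihydropyranone, cis to the C2 chain.

Key step: step 8

**Route**

Step 1
Reactants: 1 octadecanoyl chloride; 2 Meldrum's acid (2,2-dimethyl-1,3-dioxane-4,6-dione)
Product: 4 methyl 3-oxoicosanoate, via acyl Meldrum's acid 3 (not isolated)
Conditions: pyridine, CH2Cl2, 0 °C to rt; then MeOH, reflux
Reagents that add atoms: Meldrum's acid (2), CC1(C)OC(=O)CC(=O)O1; methanol, CO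
Why: C-acylation of Meldrum's acid followed by methanolysis with loss of acetone and CO2 is the standard acyl-Meldrum's-acid route to long-chain β-keto esters.

Step 2
Reactants: 4 methyl 3-oxoicosanoate
Product: 5 methyl (3S)-3-hydroxyicosanoate
Conditions: RuCl2[(S)-BINAP] (0.5 mol %), H2 (50 atm), MeOH, 50 °C
Reagents that add atoms: none
Why: Noyori asymmetric hydrogenation of a β-keto ester, in which the (S)-BINAP ligand on the chelated keto ester directs hydrogen to the ketone face that should give the (S)-carbinol.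

Step 3
Reactants: 5 methyl (3S)-3-hydroxyicosanoate
Product: 6 (3S)-3-hydroxy-N-methoxy-N-methylicosanamide
Conditions: MeNH(OMe)·HCl, i-PrMgCl, THF, −20 to 0 °C
Reagents that add atoms: N,O-dimethylhydroxylamine hydrochloride, CNOC.Cl
Why: Weinreb amide formation by aminolysis of the ester with the chloromagnesium amide, which tolerates the free hydroxyl as its magnesium alkoxide and does not touch the carbinol centre.

Step 4
Reactants: 6 (3S)-3-hydroxy-N-methoxy-N-methylicosanamide; 7 1-propynylmagnesium bromide
Product: 8 (6S)-6-hydroxytricos-2-yn-4-one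
Conditions: 1-propynylmagnesium bromide (3.5 equiv), THF, −20 to 0 °C; cold 1 M HCl quench
Reagents that add atoms: 1-propynylmagnesium bromide (7), CC#C[Mg]Br
Why: Weinreb ketone synthesis, in which the alkynyl Grignard reagent adds once to give a chelated tetrahedral intermediate that should collapse to the ynone only on acidic quench, the hydroxyl being carried as its alkoxide.

Step 5
Reactants: 8 (6S)-6-hydroxytricos-2-yn-4-one
Product: 9 (2S)-2-heptadecyl-6-methyl-2,3-dihydro-4H-pyran-4-one
Conditions: AgOTf (10 mol %), CH2Cl2, rt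
Reagents that add atoms: none
Why: 6-endo-dig oxa-Michael cycloisomerisation of a β-hydroxy ynone, in which the hydroxyl adds to the activated alkyne β-carbon and the C2 centre is retained.

Step 6
Reactants: 9 (2S)-2-heptadecyl-6-methyl-2,3-dihydro-4H-pyran-4-one
Product: 10 (2S,4R)-2-heptadecyl-6-methyl-3,4-dihydro-2H-pyran-4-ol
Conditions: NaBH4, CeCl3·7H2O, MeOH, −78 °C; NaHCO3 work-up, used at once
Reagents that add atoms: none
Why: Luche 1,2-reduction, in which hydride should attack axially on the half-chair that holds the C2 chain pseudo-equatorial, so that the new C4 hydroxyl is pseudo-equatorial and cis to the chain (substrate control, 4R).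

Step 7
Reactants: 10 (2S,4R)-2-heptadecyl-6-methyl-3,4-dihydro-2H-pyran-4-ol
Product: 11 tert-butyl{[(2S,4R)-2-heptadecyl-6-methyl-3,4-dihydro-2H-pyran-4-yl]oxy}dimethylsilane
Conditions: TBSCl, imidazole, DMF, 0 °C to rt
Reagents that add atoms: tert-butyldimethylsilyl chloride, CC(C)(C)[Si](C)(C)Cl
Why: Imidazole-mediated silylation of a secondary allylic alcohol, run under basic conditions that should spare the acid-labile enol ether.

Step 8
Reactants: 11 tert-butyl{[(2S,4R)-2-heptadecyl-6-methyl-3,4-dihydro-2H-pyran-4-yl]oxy}dimethylsilane; 12 acryloyl chloride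
Product: 16 (2S,4R)-4-[(tert-butyldimethylsilyl)oxy]-2-heptadecyl-2,3,4,6,7,8-hexahydro-5H-chromen-5-one, via dienone 13 (not isolated), via trienol 14 (not isolated), via dienol 15 (not isolated)
Conditions: acryloyl chloride, AgOTf, 2,6-di-tert-butyl-4-methylpyridine, ClCH2CH2Cl, −30 °C to rt; then 70 °C
Reagents that add atoms: acryloyl chloride (12), C=CC(=O)Cl
Why: Proposed new method: acryloyl triflate, formed in the flask from 12 and AgOTf, should acylate the only nucleophilic carbon of the enol ether (C5 of the dihydropyran, the future C4a) and, after loss of a proton to the hindered pyridine, give the cross-conjugated β-alkoxy dienone 13. The pyridinium triflate left in the flask should then enolise 13 reversibly through its ring methyl group, now vinylogous to the ketone, to the (E)-configured 2-alkoxy-4-hydroxyhexatriene 14, which should close on warming to dienol 15 and ketonise to the vinylogous ester 16. The closest known reaction types are the Friedel–Crafts-type β-acylation of enol ethers and glycals with activated acyl halides, the formal [3+3] annulation of enamines with acryloyl chloride, and the thermal 6π electrocyclisation of 2-oxygenated hexatrienes. Ring B closes by a disrotatory 6π electrocyclisation of 14 (in polar terms a 6-endo-trig vinylogous Michael addition of the methylidene carbon to the vinyl ketone), its second new bond comes from the intermolecular acylation, and no new stereocentre is formed, C2 and C4 being spectators. The step needs the acyl carbon and not the β-carbon of the electrophile to bond to the enol ether carbon, which the hard acyl triflate and the single nucleophilic site should secure, and it needs closure from the methyl group, the only position from which a six-membered ring can form. Ionisation of the allylic silyl ether should be held back by the buffer and the low temperature of the acylation, and Nazarov closure of 13 should be disfavoured because the β-alkoxy group stabilises the pentadienyl cation.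

Step 9
Reactants: 16 (2S,4R)-4-[(tert-butyldimethylsilyl)oxy]-2-heptadecyl-2,3,4,6,7,8-hexahydro-5H-chromen-5-one
Product: 17 (2S,4R)-2-heptadecyl-4-hydroxy-2,3,4,6,7,8-hexahydro-5H-chromen-5-one
Conditions: HF·pyridine, pyridine, THF, 0 °C to rt
Reagents that add atoms: none
Why: Buffered fluoride desilylation should remove the silyl ether without acid- or base-induced ionisation or elimination at C4, whose configuration is kept.

**Compound list**

1 | octadecanoyl chloride | CCCCCCCCCCCCCCCCCC(=O)Cl | starting material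
2 | Meldrum's acid (2,2-dimethyl-1,3-dioxane-4,6-dione) | CC1(C)OC(=O)CC(=O)O1 | starting material
3 | acyl Meldrum's acid, 5-(1-hydroxyoctadecylidene)-2,2-dimethyl-1,3-dioxane-4,6-dione | CCCCCCCCCCCCCCCCCC(O)=C1C(=O)OC(C)(C)OC1=O | intermediate
4 | methyl 3-oxoicosanoate | CCCCCCCCCCCCCCCCCC(=O)CC(=O)OC | intermediate
5 | methyl (3S)-3-hydroxyicosanoate | CCCCCCCCCCCCCCCCC[C@H](O)CC(=O)OC | intermediate
6 | (3S)-3-hydroxy-N-methoxy-N-methylicosanamide | CCCCCCCCCCCCCCCCC[C@H](O)CC(=O)N(C)OC | intermediate
7 | 1-propynylmagnesium bromide | CC#C[Mg]Br | starting material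
8 | (6S)-6-hydroxytricos-2-yn-4-one | CCCCCCCCCCCCCCCCC[C@H](O)CC(=O)C#CC | intermediate
9 | (2S)-2-heptadecyl-6-methyl-2,3-dihydro-4H-pyran-4-one | CCCCCCCCCCCCCCCCC[C@H]1CC(=O)C=C(C)O1 | intermediate
10 | (2S,4R)-2-heptadecyl-6-methyl-3,4-dihydro-2H-pyran-4-ol | CCCCCCCCCCCCCCCCC[C@H]1C[C@@H](O)C=C(C)O1 | intermediate
11 | tert-butyl{[(2S,4R)-2-heptadecyl-6-methyl-3,4-dihydro-2H-pyran-4-yl]oxy}dimethylsilane | CCCCCCCCCCCCCCCCC[C@H]1C[C@@H](O[Si](C)(C)C(C)(C)C)C=C(C)O1 | intermediate
12 | acryloyl chloride (prop-2-enoyl chloride) | C=CC(=O)Cl | starting material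
13 | dienone, 1-[(2S,4R)-4-[(tert-butyldimethylsilyl)oxy]-2-heptadecyl-6-methyl-3,4-dihydro-2H-pyran-5-yl]prop-2-en-1-one | CCCCCCCCCCCCCCCCC[C@H]1C[C@@H](O[Si](C)(C)C(C)(C)C)C(C(=O)C=C)=C(C)O1 | intermediate
14 | trienol, (1E)-1-[(2S,4R)-4-[(tert-butyldimethylsilyl)oxy]-2-heptadecyl-6-methylideneoxan-5-ylidene]prop-2-en-1-ol | CCCCCCCCCCCCCCCCC[C@H]1C[C@@H](O[Si](C)(C)C(C)(C)C)/C(=C(\O)C=C)C(=C)O1 | intermediate
15 | dienol, (2S,4R)-4-[(tert-butyldimethylsilyl)oxy]-2-heptadecyl-3,4,7,8-tetrahydro-2H-chromen-5-ol | CCCCCCCCCCCCCCCCC[C@H]1C[C@@H](O[Si](C)(C)C(C)(C)C)C2=C(CCC=C2O)O1 | intermediate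
16 | (2S,4R)-4-[(tert-butyldimethylsilyl)oxy]-2-heptadecyl-2,3,4,6,7,8-hexahydro-5H-chromen-5-one | CCCCCCCCCCCCCCCCC[C@H]1C[C@@H](O[Si](C)(C)C(C)(C)C)C2=C(CCCC2=O)O1 | intermediate
17 | (2S,4R)-2-heptadecyl-4-hydroxy-2,3,4,6,7,8-hexahydro-5H-chromen-5-one | CCCCCCCCCCCCCCCCC[C@H]1C[C@@H](O)C2=C(CCCC2=O)O1 | target

**Step count and risks**

Total step count: 9. Longest linear sequence: 9 steps (from octadecanoyl chloride).

Steps most likely to fail:

1. Step 8. The acryloyl electrophile may polymerise or add through its β-carbon. The allylic C4 silyloxy group may ionise before or after acylation. The dienone may fail to enolise through the methyl group and close. The fallback sets out from 11 and makes the two bonds one after the other by known reactions.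
   - Vilsmeier–Haack formylation of 11 (POCl3, DMF, 0 °C; aqueous NaOAc) would give (2S,4R)-4-[(tert-butyldimethylsilyl)oxy]-2-heptadecyl-6-methyl-3,4-dihydro-2H-pyran-5-carbaldehyde F1.
   - Vinylmagnesium bromide (THF, −78 °C) would give the divinyl carbinol 1-[(2S,4R)-4-[(tert-butyldimethylsilyl)oxy]-2-heptadecyl-6-methyl-3,4-dihydro-2H-pyran-5-yl]prop-2-en-1-ol F2, and MnO2 (CH2Cl2) would oxidise it to dienone 13, now isolated.
   - Soft enolisation of 13 with TBSOTf and Et3N (CH2Cl2, 0 °C) would give the silyl trienol ether F3.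
   - Thermal 6π electrocyclisation of F3 (toluene, 90–110 °C) would give the bicyclic bis-silyl dienol ether F4.
   - HF·pyridine would remove both silyl groups, and the fallback comes back to the route at target 17.

2. Step 9. Fluoride or adventitious acid may ionise the C4–O bond next to the vinylogous ester, leading to elimination towards the 2H-chromenone or to epimerisation at C4. The fallback sets out from 10 and uses a protecting group that is removed oxidatively at neutral pH.
   - NaH and 4-methoxybenzyl chloride (DMF, 0 °C) would give (2S,4R)-2-heptadecyl-4-[(4-methoxybenzyl)oxy]-6-methyl-3,4-dihydro-2H-pyran F5.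
   - The conditions of step 8 would take F5 through the dienone 1-[(2S,4R)-2-heptadecyl-4-[(4-methoxybenzyl)oxy]-6-methyl-3,4-dihydro-2H-pyran-5-yl]prop-2-en-1-one F6 (not isolated) to (2S,4R)-2-heptadecyl-4-[(4-methoxybenzyl)oxy]-2,3,4,6,7,8-hexahydro-5H-chromen-5-one F7.
   - DDQ (CH2Cl2, pH 7 buffer, 0 °C) would cleave the benzyl ether, and the fallback comes back to the route at target 17.

3. Step 4. The liberated N,O-dimethylhydroxylamine or a second alkynyl group may add in conjugate fashion to the ynone during quench, and the magnesium aldolate may undergo retro-aldol cleavage. The fallback sets out from 6 and avoids the ynone and the silver-catalysed closure.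
   - Acylation of excess lithium enolate of acetone (LDA, THF, −78 °C) with 6 would give (6S)-6-hydroxytricosane-2,4-dione F8.
   - Acid-catalysed cyclodehydration of F8 (TsOH, CH2Cl2, rt) would close ring A, and the fallback comes back to the route at dihydropyranone 9.

**Further compounds**

F1 | step 8 | (2S,4R)-4-[(tert-butyldimethylsilyl)oxy]-2-heptadecyl-6-methyl-3,4-dihydro-2H-pyran-5-carbaldehyde | CCCCCCCCCCCCCCCCC[C@H]1C[C@@H](O[Si](C)(C)C(C)(C)C)C(C=O)=C(C)O1
F2 | step 8 | 1-[(2S,4R)-4-[(tert-butyldimethylsilyl)oxy]-2-heptadecyl-6-methyl-3,4-dihydro-2H-pyran-5-yl]prop-2-en-1-ol (both carbinol epimers) | CCCCCCCCCCCCCCCCC[C@H]1C[C@@H](O[Si](C)(C)C(C)(C)C)C(C(O)C=C)=C(C)O1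
F3 | step 8 | tert-butyl{[(1E)-1-[(2S,4R)-4-[(tert-butyldimethylsilyl)oxy]-2-heptadecyl-6-methylideneoxan-5-ylidene]prop-2-en-1-yl]oxy}dimethylsilane | CCCCCCCCCCCCCCCCC[C@H]1C[C@@H](O[Si](C)(C)C(C)(C)C)/C(=C(\O[Si](C)(C)C(C)(C)C)C=C)C(=C)O1
F4 | step 8 | tert-butyl{[(2S,4R)-5-[(tert-butyldimethylsilyl)oxy]-2-heptadecyl-3,4,7,8-tetrahydro-2H-chromen-4-yl]oxy}dimethylsilane | CCCCCCCCCCCCCCCCC[C@H]1C[C@@H](O[Si](C)(C)C(C)(C)C)C2=C(CCC=C2O[Si](C)(C)C(C)(C)C)O1
F5 | step 9 | (2S,4R)-2-heptadecyl-4-[(4-methoxybenzyl)oxy]-6-methyl-3,4-dihydro-2H-pyran | CCCCCCCCCCCCCCCCC[C@H]1C[C@@H](OCc2ccc(OC)cc2)C=C(C)O1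
F6 | step 9 | 1-[(2S,4R)-2-heptadecyl-4-[(4-methoxybenzyl)oxy]-6-methyl-3,4-dihydro-2H-pyran-5-yl]prop-2-en-1-one | CCCCCCCCCCCCCCCCC[C@H]1C[C@@H](OCc2ccc(OC)cc2)C(C(=O)C=C)=C(C)O1
F7 | step 9 | (2S,4R)-2-heptadecyl-4-[(4-methoxybenzyl)oxy]-2,3,4,6,7,8-hexahydro-5H-chromen-5-one | CCCCCCCCCCCCCCCCC[C@H]1C[C@@H](OCc2ccc(OC)cc2)C3=C(CCCC3=O)O1
F8 | step 4 | (6S)-6-hydroxytricosane-2,4-dione | CCCCCCCCCCCCCCCCC[C@H](O)CC(=O)CC(C)=O
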